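**Retrosynthetic overview**

- The strategy rests on the conjugated (13E,15E)-diene (labdane-type numbering, C18 = carboxyl carbon): the trisubstituted C13=C14 olefin with its C13 methyl, joined through the C14–C15 bond to the disubstituted C15=C16 olefin next to the C17 methyl stereocentre.
- Acid 20 ⇒ C18 primary alcohol 18 ⇒ silyl ether 17. Cutting C13–CH3 and C14–C15 of 17 gives terminal alkyne 8, AlMe3 14 and (R,E)-vinyl iodide 13, joined in one pot by methylalumination and Negishi coupling.
- Alkyne 8 ⇒ methyl ketone 4 (enol phosphate elimination) ⇒ hydroxy ketone 3 ⇒ (−)-sclareol 1. Iodide 13 ⇒ aldehyde 12 (Takai olefination) ⇒ hydroxy ester 9.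
- No ring is formed: ring A (C1–C5, C10) and ring B (C5–C10) with the C5 and C10 stereocentres come intact from sclareol; only the C8=C9 olefin is introduced into ring B.

Key step: step 8

Assumption: commercial (−)-sclareol and methyl (S)-3-hydroxy-2-methylpropanoate are taken as enantiopure, so C5, C10 and C17 come from the chiral pool and the route creates no stereocentre.

**Route**

Step 1
Reactants: 1 (−)-sclareol, (1R,2R,4aS,8aS)-1-[(3R)-3-hydroxy-3-methylpent-4-en-1-yl]-2,5,5,8a-tetramethyldecahydronaphthalen-2-ol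
Product: 3 4-[(1R,2R,4aS,8aS)-2-hydroxy-2,5,5,8a-tetramethyldecahydronaphthalen-1-yl]butan-2-one, via side-chain 13,14,15-triol 2 (not isolated)
Conditions: OsO4 (2 mol%), NaIO4 (4 equiv), 2,6-lutidine (2 equiv), dioxane/H2O 3:1, rt
Reagents that add atoms: none
Why: Lemieux–Johnson oxidation, in which the vinyl group (the only olefin) is dihydroxylated and periodate cleaves the resulting triol at C14–C15 and C13–C14, so that C13 keeps its own oxygen as the ketone while the lutidine buffer should keep the hydroxy ketone from dehydrating to its cyclic enol ether, which would be degraded further.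

Step 2
Reactants: 3 8α-hydroxy methyl ketone
Product: 4 4-[(4aS,8aS)-2,5,5,8a-tetramethyl-3,4,4a,5,6,7,8,8a-octahydronaphthalen-1-yl]butan-2-one
Conditions: PPh3 (1.2 equiv), I2 (1.2 equiv), CH2Cl2, rt
Reagents that add atoms: none
Why: PPh3/I2 dehydration of a tertiary alcohol by an E1 path, in which the C8 hydroxyl leaves as an alkoxyphosphonium ion and the C8 cation loses H-9 under the equilibrating HI that is formed, which should give the most substituted, tetrasubstituted C8=C9 olefin and removes the C8 and C9 stereocentres while C5 and C10 are untouched.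

Step 3
Reactants: 4 C8=C9 ene methyl ketone
Product: 6 diethyl 4-[(4aS,8aS)-2,5,5,8a-tetramethyl-3,4,4a,5,6,7,8,8a-octahydronaphthalen-1-yl]but-1-en-2-yl phosphate, via lithium enolate 5 (not isolated)
Conditions: LiN(iPr)2 (1.1 equiv), THF, −78 °C; ClP(O)(OEt)2 (1.2 equiv), −78 °C → rt
Reagents that add atoms: diethyl chlorophosphate, CCOP(=O)(Cl)OCC
Why: kinetic enolisation of the methyl ketone with the hindered amide base at −78 °C should take the methyl side, and O-phosphorylation of the enolate then gives the terminal enol phosphate (first stage of the enol phosphate route from methyl ketones to terminal alkynes).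

Step 4
Reactants: 6 terminal enol phosphate
Product: 8 (4aS,8aS)-1-(but-3-yn-1-yl)-2,5,5,8a-tetramethyl-3,4,4a,5,6,7,8,8a-octahydronaphthalene, via lithium acetylide 7 (not isolated)
Conditions: LiN(iPr)2 (2.5 equiv), THF, −78 °C → rt; then H2O
Reagents that add atoms: none
Why: base-induced β-elimination of diethyl phosphate from the enol phosphate gives the alkyne, which the excess base holds as its acetylide, so that isomerisation to an allene or internal alkyne should be suppressed until the aqueous quench.

Step 5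
Reactants: 9 methyl (S)-3-hydroxy-2-methylpropanoate
Product: 10 methyl (S)-3-[(tert-butyldimethylsilyl)oxy]-2-methylpropanoate
Conditions: TBSCl (1.1 equiv), imidazole (2 equiv), CH2Cl2, 0 °C → rt
Reagents that add atoms: tert-butyldimethylsilyl chloride, CC(C)(C)[Si](C)(C)Cl
Why: standard imidazole-mediated silylation of a primary alcohol, too weakly basic to touch the α-stereocentre of the ester.

Step 6
Reactants: 10 silyloxy ester
Product: 12 (S)-3-[(tert-butyldimethylsilyl)oxy]-2-methylpropanal, via aluminium hemiacetal 11 (not isolated)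
Conditions: iBu2AlH (1.1 equiv), CH2Cl2, −78 °C; MeOH, then aq. KNaC4H4O6 (potassium sodium tartrate); used crude
Reagents that add atoms: none
Why: partial hydride reduction of an ester, in which the tetrahedral aluminium hemiacetal is stable at −78 °C and releases the aldehyde only on work-up, and the cold neutral work-up without chromatography should preserve the α-stereocentre.

Step 7
Reactants: 12 (S)-silyloxy aldehyde
Product: 13 (R,E)-tert-butyl[(4-iodo-2-methylbut-3-en-1-yl)oxy]dimethylsilane
Conditions: CrCl2 (6 equiv), CHI3 (2 equiv), dioxane/THF 6:1, 0 °C → rt, dark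
Reagents that add atoms: iodoform, IC(I)I
Why: Takai olefination, in which the geminal dichromium species from CHI3 and CrCl2 adds to the aldehyde and eliminates from the less crowded rotamer to give the E-iodoalkene under non-basic conditions that should not epimerise the α-carbon (the descriptor changes from S to R only through the priority change).

Step 8
Reactants: 8 terminal alkyne; 13 (R,E)-vinyl iodide; 14 trimethylaluminium
Product: 17 tert-butyl{[(2R,3E,5E)-2,6-dimethyl-8-[(4aS,8aS)-2,5,5,8a-tetramethyl-3,4,4a,5,6,7,8,8a-octahydronaphthalen-1-yl]octa-3,5-dien-1-yl]oxy}dimethylsilane, via E-alkenyldimethylalane 15 (not isolated), via E-alkenylzinc chloride 16 (not isolated)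
Conditions: AlMe3 (2 equiv), Cp2ZrCl2 (0.25 equiv), CH2Cl2, 0 °C → rt; volatiles removed in vacuo; then 13 (0.8 equiv), ZnCl2 (1 equiv), Pd(PPh3)4 (5 mol%), THF, rt
Reagents that add atoms: trimethylaluminium (compound 14), C[Al](C)C
Why: Cp2ZrCl2 and AlMe3 form a methylzirconocene–aluminate pair that adds methyl and metal syn across the terminal alkyne of 8 with methyl at the internal carbon C13, and exchange to aluminium leaves the E-alkenylalane 15 (zirconium-catalysed methylalumination of 1-alkynes is the closest known reaction type). ZnCl2 takes over the alkenyl group as 16, the C–I bond of 13 adds oxidatively to zerovalent palladium with retention, and transmetalation followed by reductive elimination from divalent palladium forms the C14–C15 bond with retention at both olefins (Negishi alkenyl–alkenyl coupling). No ring is closed and no stereocentre is created; the syn addition fixes the E geometry of C13=C14, and the E geometry of C15=C16 and the R configuration at C17 are carried over from 13. The step needs regioselectivity (methyl to C13, secured by the terminal alkyne with its unbranched alkyl substituent), chemoselectivity (the tetrasubstituted C8=C9 olefin is too hindered to carbometalate or insert) and transfer of alkenyl in preference to methyl to palladium (secured by removing excess AlMe3 before the coupling and by relaying the sp2 group through zinc). C17 cannot epimerise because it carries a silyloxymethyl group and no carbonyl.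

Step 9
Reactants: 17 diene silyl ether
Product: 18 (2R,3E,5E)-2,6-dimethyl-8-[(4aS,8aS)-2,5,5,8a-tetramethyl-3,4,4a,5,6,7,8,8a-octahydronaphthalen-1-yl]octa-3,5-dien-1-ol
Conditions: Bu4NF (1.5 equiv), THF, 0 °C → rt
Reagents that add atoms: none
Why: fluoride-induced cleavage of the primary silyl ether, driven by the strong Si–F bond, to which no other group in the molecule responds.

Step 10
Reactants: 18 dienol
Product: 19 (2R,3E,5E)-2,6-dimethyl-8-[(4aS,8aS)-2,5,5,8a-tetramethyl-3,4,4a,5,6,7,8,8a-octahydronaphthalen-1-yl]octa-3,5-dienal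
Conditions: Dess–Martin periodinane (1.3 equiv), NaHCO3, CH2Cl2, 0 °C; crude aldehyde used at once
Reagents that add atoms: none
Why: Dess–Martin oxidation of a primary alcohol, run cold and buffered with NaHCO3 so that neither acid nor base strong enough to epimerise C17 or to move the C15=C16 olefin into conjugation should be present.

Step 11
Reactants: 19 dienal
Product: 20 (2R,3E,5E)-2,6-dimethyl-8-[(4aS,8aS)-2,5,5,8a-tetramethyl-3,4,4a,5,6,7,8,8a-octahydronaphthalen-1-yl]octa-3,5-dienoic acid
Conditions: NaClO2 (3 equiv), NaH2PO4 (3 equiv), 2-methyl-2-butene (20 equiv), t-BuOH/H2O, 0 °C → rt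
Reagents that add atoms: sodium chlorite, [Na+].[O-]Cl=O
Why: Pinnick oxidation, in which chlorous acid adds to the aldehyde and fragments to the acid at about pH 4, where the α-stereocentre should be stable, while the large excess of 2-methyl-2-butene traps the HOCl before it can attack the diene or the C8=C9 olefin.

**Compound list**

1 | (−)-sclareol, (1R,2R,4aS,8aS)-1-[(3R)-3-hydroxy-3-methylpent-4-en-1-yl]-2,5,5,8a-tetramethyldecahydronaphthalen-2-ol | C=C[C@](C)(O)CC[C@@H]1[C@@]2(C)CCCC(C)(C)[C@@H]2CC[C@@]1(C)O | starting material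
2 | (3R)-5-[(1R,2R,4aS,8aS)-2-hydroxy-2,5,5,8a-tetramethyldecahydronaphthalen-1-yl]-3-methylpentane-1,2,3-triol, both C2 epimers | OCC(O)[C@](C)(O)CC[C@@H]1[C@@]2(C)CCCC(C)(C)[C@@H]2CC[C@@]1(C)O | intermediate
3 | 4-[(1R,2R,4aS,8aS)-2-hydroxy-2,5,5,8a-tetramethyldecahydronaphthalen-1-yl]butan-2-one | CC(=O)CC[C@@H]1[C@@]2(C)CCCC(C)(C)[C@@H]2CC[C@@]1(C)O | intermediate
4 | 4-[(4aS,8aS)-2,5,5,8a-tetramethyl-3,4,4a,5,6,7,8,8a-octahydronaphthalen-1-yl]butan-2-one | CC1=C(CCC(C)=O)[C@@]2(C)CCCC(C)(C)[C@@H]2CC1 | intermediate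
5 | lithium 4-[(4aS,8aS)-2,5,5,8a-tetramethyl-3,4,4a,5,6,7,8,8a-octahydronaphthalen-1-yl]but-1-en-2-olate | CC1=C(CCC(=C)O[Li])[C@@]2(C)CCCC(C)(C)[C@@H]2CC1 | intermediate
6 | diethyl 4-[(4aS,8aS)-2,5,5,8a-tetramethyl-3,4,4a,5,6,7,8,8a-octahydronaphthalen-1-yl]but-1-en-2-yl phosphate | CC1=C(CCC(=C)OP(=O)(OCC)OCC)[C@@]2(C)CCCC(C)(C)[C@@H]2CC1 | intermediate
7 | {4-[(4aS,8aS)-2,5,5,8a-tetramethyl-3,4,4a,5,6,7,8,8a-octahydronaphthalen-1-yl]but-1-yn-1-yl}lithium | CC1=C(CCC#C[Li])[C@@]2(C)CCCC(C)(C)[C@@H]2CC1 | intermediate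
8 | (4aS,8aS)-1-(but-3-yn-1-yl)-2,5,5,8a-tetramethyl-3,4,4a,5,6,7,8,8a-octahydronaphthalene | CC1=C(CCC#C)[C@@]2(C)CCCC(C)(C)[C@@H]2CC1 | intermediate
9 | methyl (S)-3-hydroxy-2-methylpropanoate | COC(=O)[C@@H](C)CO | starting material
10 | methyl (S)-3-[(tert-butyldimethylsilyl)oxy]-2-methylpropanoate | COC(=O)[C@@H](C)CO[Si](C)(C)C(C)(C)C | intermediate
11 | diisobutylaluminium hemiacetal of 10, (2S)-3-[(tert-butyldimethylsilyl)oxy]-1-methoxy-2-methylpropan-1-olate on Al(iBu)2, both C1 epimers | COC(O[Al](CC(C)C)CC(C)C)[C@@H](C)CO[Si](C)(C)C(C)(C)C | intermediate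
12 | (S)-3-[(tert-butyldimethylsilyl)oxy]-2-methylpropanal | O=C[C@@H](C)CO[Si](C)(C)C(C)(C)C | intermediate
13 | (R,E)-tert-butyl[(4-iodo-2-methylbut-3-en-1-yl)oxy]dimethylsilane | I/C=C/[C@@H](C)CO[Si](C)(C)C(C)(C)C | intermediate
14 | trimethylaluminium | C[Al](C)C | starting material
15 | dimethyl{(1E)-2-methyl-4-[(4aS,8aS)-2,5,5,8a-tetramethyl-3,4,4a,5,6,7,8,8a-octahydronaphthalen-1-yl]but-1-en-1-yl}alane | CC1=C(CC/C(C)=C/[Al](C)C)[C@@]2(C)CCCC(C)(C)[C@@H]2CC1 | intermediate
16 | chloro{(1E)-2-methyl-4-[(4aS,8aS)-2,5,5,8a-tetramethyl-3,4,4a,5,6,7,8,8a-octahydronaphthalen-1-yl]but-1-en-1-yl}zinc | CC1=C(CC/C(C)=C/[Zn]Cl)[C@@]2(C)CCCC(C)(C)[C@@H]2CC1 | intermediate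
17 | tert-butyl{[(2R,3E,5E)-2,6-dimethyl-8-[(4aS,8aS)-2,5,5,8a-tetramethyl-3,4,4a,5,6,7,8,8a-octahydronaphthalen-1-yl]octa-3,5-dien-1-yl]oxy}dimethylsilane | CC1=C(CC/C(C)=C/C=C/[C@@H](C)CO[Si](C)(C)C(C)(C)C)[C@@]2(C)CCCC(C)(C)[C@@H]2CC1 | intermediate
18 | (2R,3E,5E)-2,6-dimethyl-8-[(4aS,8aS)-2,5,5,8a-tetramethyl-3,4,4a,5,6,7,8,8a-octahydronaphthalen-1-yl]octa-3,5-dien-1-ol | CC1=C(CC/C(C)=C/C=C/[C@@H](C)CO)[C@@]2(C)CCCC(C)(C)[C@@H]2CC1 | intermediate
19 | (2R,3E,5E)-2,6-dimethyl-8-[(4aS,8aS)-2,5,5,8a-tetramethyl-3,4,4a,5,6,7,8,8a-octahydronaphthalen-1-yl]octa-3,5-dienal | CC1=C(CC/C(C)=C/C=C/[C@@H](C)C=O)[C@@]2(C)CCCC(C)(C)[C@@H]2CC1 | intermediate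
20 | (2R,3E,5E)-2,6-dimethyl-8-[(4aS,8aS)-2,5,5,8a-tetramethyl-3,4,4a,5,6,7,8,8a-octahydronaphthalen-1-yl]octa-3,5-dienoic acid | CC1=C(CC/C(C)=C/C=C/[C@@H](C)C(=O)O)[C@@]2(C)CCCC(C)(C)[C@@H]2CC1 | target

**Step count**

Total steps: 11. Longest linear sequence: 8 steps (steps 1–4 and 8–11, from sclareol); the iodide branch (steps 5–7) joins at step 8.

**Steps most likely to fail**

1. Step 8 (key step). Carbometalation and coupling share one flask, so incomplete or regio-imperfect methylalumination, transfer of methyl instead of alkenyl from aluminium to palladium, or homocoupling of the iodide could erode the diene. The fallback sets out from 8 and 13 and returns at 17; it separates the two events and reverses the polarity of the coupling. The alkenylalane 15 is made as in step 8 and quenched with I2 in THF at −30 °C to give the isolable alkenyl iodide (4aS,8aS)-1-[(3E)-4-iodo-3-methylbut-3-en-1-yl]-2,5,5,8a-tetramethyl-3,4,4a,5,6,7,8,8a-octahydronaphthalene F1, which can be purified free of aluminium residues and regioisomers. Iodide 13 becomes the nucleophile: iodine–lithium exchange with t-BuLi (2 equiv, Et2O, −78 °C) should give the vinyllithium [(1E,3R)-4-[(tert-butyldimethylsilyl)oxy]-3-methylbut-1-en-1-yl]lithium F2, which ZnCl2 converts into the alkenylzinc chloride chloro[(1E,3R)-4-[(tert-butyldimethylsilyl)oxy]-3-methylbut-1-en-1-yl]zinc F3. Coupling of F3 with F1 under Pd(PPh3)4 catalysis in THF at rt should give 17 with retention at both olefins.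

2. Step 2. The C8 cation may lose a proton toward C7 or the C8 methyl instead of C9, or be captured by the side-chain carbonyl to give the cyclic enol ether. The fallback sets out from 3 and returns at 4; it masks the carbonyl and dehydrates under fully equilibrating acid in one operation. Ethylene glycol with catalytic p-TsOH in refluxing benzene, with azeotropic removal of water, should give the dioxolane 2-methyl-2-{2-[(4aS,8aS)-2,5,5,8a-tetramethyl-3,4,4a,5,6,7,8,8a-octahydronaphthalen-1-yl]ethyl}-1,3-dioxolane F4 with the olefin in the thermodynamically preferred tetrasubstituted C8=C9 position. Pyridinium p-toluenesulfonate in wet acetone at rt then releases ketone 4.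

3. Step 10. The α-branched β,γ-unsaturated aldehyde 19 may epimerise at C17 or let the C15=C16 olefin slip into conjugation during isolation and handling. The fallback sets out from 18 and returns at the target 20, without isolating 19. The alcohol is oxidised directly to the acid in one flask with catalytic TEMPO and PhI(OAc)2 in MeCN/aqueous pH 7 phosphate buffer at 0 °C → rt. The oxoammonium salt oxidises first the alcohol and then the aldehyde hydrate as it forms, so the aldehyde should never accumulate or be concentrated. This fallback makes no new compound (F0).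

**Further compounds**

F1 | step 8 | (4aS,8aS)-1-[(3E)-4-iodo-3-methylbut-3-en-1-yl]-2,5,5,8a-tetramethyl-3,4,4a,5,6,7,8,8a-octahydronaphthalene | CC1=C(CC/C(C)=C/I)[C@@]2(C)CCCC(C)(C)[C@@H]2CC1
F2 | step 8 | [(1E,3R)-4-[(tert-butyldimethylsilyl)oxy]-3-methylbut-1-en-1-yl]lithium | [Li]/C=C/[C@@H](C)CO[Si](C)(C)C(C)(C)C
F3 | step 8 | chloro[(1E,3R)-4-[(tert-butyldimethylsilyl)oxy]-3-methylbut-1-en-1-yl]zinc | Cl[Zn]/C=C/[C@@H](C)CO[Si](C)(C)C(C)(C)C
F4 | step 2 | 2-methyl-2-{2-[(4aS,8aS)-2,5,5,8a-tetramethyl-3,4,4a,5,6,7,8,8a-octahydronaphthalen-1-yl]ethyl}-1,3-dioxolane | CC1=C(CCC3(C)OCCO3)[C@@]2(C)CCCC(C)(C)[C@@H]2CC1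
F0 | step 10 | none | none
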